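**Strategy.** Everything rests on cutting the γ-lactone (O7–C7, C8, C17, C19; briarane numbering) at the two carbon–carbon bonds that flank C8–C17: C19–C17 and the ring-fusion bond C7–C8, which also closes the ten-membered ring. The key step exploits this oxygenated C7(O)–C8(O) junction. In one nickel-mediated operation carbon dioxide (C19) is captured at the central carbon of an alkoxyallene (C8=C17=C18), and the resulting allylnickel carboxylate adds through its oxygenated terminus C8 to a tethered Z-enal (C7), closing the carbocycle; lactonisation follows on acidification. The precursor is a ring-A cyclohexene ketal carrying a 1-(methoxymethoxy)allenyl carbinol arm at C10 and a Z-enal arm at C1.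

Key step: step 16

Remark on numbering: C1 is the quaternary ring-A carbon (Me-15); C2–C9 run along the ten-membered ring (C5 bears Me-16); C10 is the ring-fusion CH; C11 (Me-20, OH), C12 (C=O) and C13=C14 complete ring A; C17 is the lactone α-carbon (Me-18) and C19 the lactone carbonyl. The target is (1S,2R,5Z,7S,8S,9R,10S,11S,17R).

Assumption: the (R)-configured oxazaborolidinium catalyst in step 2 is taken to deliver diene 2 to the enal face that gives the (C1 S, C10 S) adduct; should the sense prove opposite, the (S)-catalyst would be used with no other change.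

**Step 1**
Reactants: 1 ethyl vinyl ketone
Product: 2 (Z)-3-(tert-butyldimethylsilyloxy)penta-1,3-diene
Conditions: TBSOTf, Et3N, Et2O, 0 °C
Reagents that add atoms: tert-butyldimethylsilyl triflate, CC(C)(C)[Si](C)(C)OS(=O)(=O)C(F)(F)F
Why: Soft enolisation and O-silylation (silyl enol ether formation) of the ethyl ketone should give the Z-configured 2-silyloxydiene, whose terminal methyl lies outside in the s-cis conformer needed for cycloaddition.

**Step 2**
Reactants: 2 (Z)-3-(tert-butyldimethylsilyloxy)penta-1,3-diene; 3 (E)-4-acetoxy-2-methylbut-2-enal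
Product: 4 ring-A Diels–Alder adduct [(1S,2S,6R)-5-(tert-butyldimethylsilyloxy)-2-formyl-2,6-dimethylcyclohex-4-en-1-yl]methyl acetate
Conditions: (R)-α,α-diphenylprolinol-derived B-(o-tolyl)oxazaborolidine (20 mol%), Tf2NH (18 mol%), CH2Cl2, −78 °C
Reagents that add atoms: none
Why: Catalytic enantioselective Diels–Alder reaction in which the nucleophilic diene terminus C11 adds to the enal β-carbon C10 (silyloxy carbon C12 para to C1), the E-geometry of 3 is transcribed into the cis relation of Me-15 and C9, and the catalyst-bound enal is attacked on one face only, which sets C1 (quaternary) and C10; the C11 methine is flattened later and need not be controlled.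

**Step 3**
Reactants: 5 (Z)-3-methylpent-2-en-4-yn-1-ol
Product: 6 (Z)-tert-butyldimethyl[(3-methylpent-2-en-4-yn-1-yl)oxy]silane
Conditions: TBSCl, imidazole, CH2Cl2, 0 °C to rt
Reagents that add atoms: tert-butyldimethylsilyl chloride, CC(C)(C)[Si](C)(C)Cl
Why: Standard silylation of the primary allylic alcohol (silyl ether protection) with no effect on the Z-alkene or the alkyne.

**Step 4**
Reactants: 6 (Z)-tert-butyldimethyl[(3-methylpent-2-en-4-yn-1-yl)oxy]silane
Product: 7 (Z)-tert-butyldimethyl[(3-methylpenta-2,4-dien-1-yl)oxy]silane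
Conditions: H2 (1 atm), Pd/CaCO3 poisoned with Pb(OAc)2, quinoline, hexane, rt
Reagents that add atoms: none
Why: Semi-hydrogenation of the terminal alkyne over poisoned palladium should stop at the vinyl group and leave the trisubstituted Z-alkene untouched.

**Step 5**
Reactants: 7 (Z)-tert-butyldimethyl[(3-methylpenta-2,4-dien-1-yl)oxy]silane; 4 ring-A Diels–Alder adduct
Product: 10 (2R)-carbinol of ring A bearing the C3–C7 chain, via alkyldiethylborane 8 (not isolated), via dialkylzinc 9 (not isolated)
Conditions: 7, Et2BH, Et2O, 0 °C; Et2Zn (neat), 0 °C, then volatiles removed in vacuo; Ti(OiPr)4, (1S,2S)-1,2-bis(trifluoromethanesulfonamido)cyclohexane (8 mol%), toluene, −20 °C, then 4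
Reagents that add atoms: none
Why: Anti-Markovnikov hydroboration of the terminal vinyl group, boron–zinc exchange and titanium/bis-sulfonamide-catalysed asymmetric 1,2-addition of the dialkylzinc to the neopentyl aldehyde should set C2 (R) under catalyst control with the (S,S)-ligand, while the acetate and the silyl enol ether are inert to the organozinc.

**Step 6**
Reactants: 10 (2R)-carbinol of ring A bearing the C3–C7 chain
Product: 11 2-O-tert-butyldimethylsilyl ether of 10
Conditions: TBSOTf, 2,6-lutidine, CH2Cl2, −78 °C to 0 °C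
Reagents that add atoms: tert-butyldimethylsilyl triflate, CC(C)(C)[Si](C)(C)OS(=O)(=O)C(F)(F)F
Why: Silyl triflate silylates the hindered neopentyl secondary alcohol (silyl ether protection), which prevents lactol formation with C9 when that carbon is oxidised later.

**Step 7**
Reactants: 11 2-O-tert-butyldimethylsilyl ether of 10
Product: 12 ring-A enone (C12=O, C13=C14)
Conditions: Pd(OAc)2 (1.1 equiv), MeCN, rt
Reagents that add atoms: none
Why: Saegusa–Ito oxidation of the regiodefined silyl enol ether should give only the C13=C14 enone, because the Diels–Alder step placed the enol ether at C12=C13 and C14 carries the only β-hydrogens.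

**Step 8**
Reactants: 12 ring-A enone (C12=O, C13=C14)
Product: 15 (11S)-α'-hydroxy enone 9-acetate, via dienol trimethylsilyl ether 13 (not isolated), via α-trimethylsilyloxy enone 14 (not isolated)
Conditions: TMSOTf, Et3N, CH2Cl2, 0 °C; dimethyldioxirane, acetone, −78 °C; citric acid, MeOH, 0 °C
Reagents that add atoms: dimethyldioxirane, CC1(C)OO1
Why: Rubottom oxidation in which the enone can enolise only toward C11 (C13 is vinylic, C1 quaternary) and the dioxirane should attack the electron-rich C11=C12 bond of 13 from the face opposite the adjacent C9H2OAc group and the C1 methyl, placing the new hydroxyl cis to the C2 arm (11S) before mild acid removes the trimethylsilyl group.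

**Step 9**
Reactants: 15 (11S)-α'-hydroxy enone 9-acetate
Product: 17 12,12-ethylenedioxy ketal 9,11-diol, via dioxolane acetate 16 (not isolated)
Conditions: TMSOCH2CH2OTMS, TMSOTf (10 mol%), CH2Cl2, −20 °C; then K2CO3, MeOH, rt
Reagents that add atoms: 1,2-bis(trimethylsilyloxy)ethane, C[Si](C)(C)OCCO[Si](C)(C)C
Why: Silyl-transfer ketalisation under TMSOTf catalysis should protect the hindered enone without double-bond migration (C1 is quaternary), and methanolysis in the same flask cleaves the primary acetate and any trimethylsilyl ether.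

**Step 10**
Reactants: 17 12,12-ethylenedioxy ketal 9,11-diol
Product: 18 C9 aldehyde
Conditions: Dess–Martin periodinane, NaHCO3, CH2Cl2, 0 °C
Reagents that add atoms: none
Why: Dess–Martin oxidation of the only primary alcohol under buffered conditions should give the aldehyde without touching the tertiary alcohol or epimerising C10.

**Step 11**
Reactants: 19 propargyl alcohol
Product: 20 3-(methoxymethoxy)prop-1-yne
Conditions: MOMCl, i-Pr2NEt, CH2Cl2, 0 °C to rt
Reagents that add atoms: chloromethyl methyl ether, COCCl
Why: O-Alkylation of the alcohol with the chloromethyl ether under amine base (acetal protection).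

**Step 12**
Reactants: 20 3-(methoxymethoxy)prop-1-yne
Product: 21 1-(methoxymethoxy)propa-1,2-diene
Conditions: KOtBu (0.3 equiv), THF, rt
Reagents that add atoms: none
Why: Base-catalysed propargyl-to-allenyl isomerisation gives the 1-alkoxyallene, the favoured isomer of a propargyl ether.

**Step 13**
Reactants: 21 1-(methoxymethoxy)propa-1,2-diene; 18 C9 aldehyde
Product: 23 (9R)-1-(methoxymethoxy)allenyl carbinol, via 1-lithio-1-(methoxymethoxy)allene 22 (not isolated)
Conditions: 21 (3 equiv), n-BuLi, THF, −78 °C; then 18, −78 °C; aq. NH4Cl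
Reagents that add atoms: none
Why: α-Lithiation of the alkoxyallene and 1,2-addition to the aldehyde, in which the first equivalent deprotonates 11-OH and the lithium alkoxide chelates the aldehyde oxygen so that attack occurs anti to C1 (chelation and Felkin–Anh models agree), which should give the 9R carbinol, 1,3-syn to 11-OH.

**Step 14**
Reactants: 23 (9R)-1-(methoxymethoxy)allenyl carbinol
Product: 24 2,7,9,11-tetraol
Conditions: TBAF, THF, 0 °C to rt
Reagents that add atoms: none
Why: Fluoride-mediated desilylation removes both silyl ethers, and the alkoxyallene, the ketal and the alcohols are stable to fluoride.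

**Step 15**
Reactants: 24 2,7,9,11-tetraol
Product: 25 Z-enal allene (C7 aldehyde)
Conditions: MnO2 (activated), CH2Cl2, rt
Reagents that add atoms: none
Why: MnO2 oxidises the primary allylic alcohol selectively (allylic oxidation) under neutral heterogeneous conditions that should preserve the Z-geometry and the alkoxyallene.

**Step 16**
Reactants: 25 Z-enal allene (C7 aldehyde)
Product: 28 (7S,8R)-α-methylene lactone macrocycle, via allylnickel carboxylate 26 (not isolated), via seco hydroxy acid 27 (not isolated)
Conditions: slow addition of 25 to Ni(cod)2 [bis(1,5-cyclooctadiene)nickel] (2 equiv), DBU (4 equiv), CO2 (1 atm), THF (0.003 M), 0 °C to rt; then HCl (1 M aq), 0 °C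
Reagents that add atoms: carbon dioxide, O=C=O
Why: Proposed new method: zerovalent nickel couples the unsubstituted C17=C18 π-bond of the alkoxyallene with CO2 (oxidative cyclisation, C19 to the nucleophilic central carbon C17) to give allylnickel carboxylate 26, whose σ-allyl form (Ni on C18) adds through its γ-terminus C8 to the tethered aldehyde C7 in a six-membered chair transition state; acid then releases hydroxy acid 27, which lactonises. The closest known reaction type is the nickel-mediated sequential addition of CO2 and an aldehyde to a terminal allene (intermolecular, aldehyde added after the nickelacycle has formed) and, for the ring size, intramolecular carbonyl allylation by allylmetal reagents; new here are the ten-membered closure, the 1-alkoxy-1-alkyl allene and the aldehyde being present from the start. The ten-membered carbocycle closes by 10-exo-trig attack of C8 on the aldehyde carbon, and the lactone by 5-exo-trig acyl substitution of O7 on C19. C8 (S) should be set by the C9 stereocentre, since in the rotamer that minimises A(1,3) strain (C9–H eclipsing C8=C17) the tether from C10 lies over the face that gives 8S; C7 (S) should follow from the chair transition state with the enal substituent equatorial and the MOM oxygen cis to C18 (chelated to nickel), which places O7 syn to O8 and C6 trans to C9 on the lactone. The step needs CO2 capture to outrun nickel–enal chemistry (CO2 in large excess at 0 °C), γ- over α-attack of the allyl unit (six-membered transition state), 1,2-addition to the Z-enal without isomerisation, and acylation by the nickel-bound 7-alkoxide rather than the free 9-OH; free hydroxyls should be tolerated by the π-allylnickel species.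

**Step 17**
Reactants: 28 (7S,8R)-α-methylene lactone macrocycle
Product: 29 (17R)-α-methyl lactone
Conditions: H2 (3 atm), [Rh(nbd)(dppb)]BF4 (5 mol%), CH2Cl2, rt
Reagents that add atoms: none
Why: Hydroxyl-directed homogeneous hydrogenation in which 9-OH binds the cationic rhodium and delivers H2 to the face of the exocyclic 1,1-disubstituted alkene on which C9 lies, which should give 17R (Me-18 cis to the C8 oxygen) and leave the trisubstituted C5=C6 and the hindered C13=C14 alkenes untouched.

**Step 18**
Reactants: 29 (17R)-α-methyl lactone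
Product: 30 2,9-diacetate
Conditions: Ac2O, pyridine, DMAP (cat.), CH2Cl2, 0 °C to rt
Reagents that add atoms: acetic anhydride, CC(=O)OC(C)=O
Why: DMAP-catalysed acylation of the two secondary alcohols at C2 and C9, with the hindered tertiary 11-OH left free.

**Step 19**
Reactants: 30 2,9-diacetate
Product: 31 target lactone CNP0255369.2
Conditions: CF3CO2H/H2O (9:1), CH2Cl2, 0 °C to rt
Reagents that add atoms: water, O
Why: Acid hydrolysis (acetal cleavage) should convert the dioxolane into the enone and the methoxymethyl acetal into the tertiary 8-OH in one operation, while the acetates, the lactone and all stereocentres are unaffected.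

**Compound list**

1 | ethyl vinyl ketone (pent-1-en-3-one) | CCC(=O)C=C | starting material
2 | (Z)-3-(tert-butyldimethylsilyloxy)penta-1,3-diene | C=C/C(O[Si](C)(C)C(C)(C)C)=C/C | intermediate
3 | (E)-4-acetoxy-2-methylbut-2-enal | CC(=O)OC/C=C(\C)C=O | starting material
4 | [(1S,2S,6R)-5-(tert-butyldimethylsilyloxy)-2-formyl-2,6-dimethylcyclohex-4-en-1-yl]methyl acetate (ring A; ring positions 1, 2, 6 = C10, C1, C11) | CC(=O)OC[C@@H]1[C@](C)(CC=C(O[Si](C)(C)C(C)(C)C)[C@@H]1C)C=O | intermediate
5 | (Z)-3-methylpent-2-en-4-yn-1-ol | C#C/C(C)=C\CO | starting material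
6 | (Z)-tert-butyldimethyl[(3-methylpent-2-en-4-yn-1-yl)oxy]silane | C#C/C(C)=C\CO[Si](C)(C)C(C)(C)C | intermediate
7 | (Z)-tert-butyldimethyl[(3-methylpenta-2,4-dien-1-yl)oxy]silane | C=C/C(C)=C\CO[Si](C)(C)C(C)(C)C | intermediate
8 | diethyl[(Z)-5-(tert-butyldimethylsilyloxy)-3-methylpent-3-en-1-yl]borane | CCB(CC)CC/C(C)=C\CO[Si](C)(C)C(C)(C)C | intermediate
9 | bis[(Z)-5-(tert-butyldimethylsilyloxy)-3-methylpent-3-en-1-yl]zinc | CC(C)(C)[Si](C)(C)OC/C=C(/C)CC[Zn]CC/C(C)=C\CO[Si](C)(C)C(C)(C)C | intermediate
10 | adduct 4 with the formyl group converted into (2R)-CH(OH)CH2CH2C(Me)=CHCH2OTBS (5Z) | CC(=O)OC[C@@H]1[C@](C)(CC=C(O[Si](C)(C)C(C)(C)C)[C@@H]1C)[C@H](O)CC/C(C)=C\CO[Si](C)(C)C(C)(C)C | intermediate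
11 | 2-O-TBS ether of 10 | CC(=O)OC[C@@H]1[C@](C)(CC=C(O[Si](C)(C)C(C)(C)C)[C@@H]1C)[C@H](O[Si](C)(C)C(C)(C)C)CC/C(C)=C\CO[Si](C)(C)C(C)(C)C | intermediate
12 | ring-A enone (C12=O, C13=C14; C11–H epimerisable), 9-acetate, 2,7-bis-TBS ether | CC(=O)OC[C@@H]1[C@](C)(C=CC(=O)[C@@H]1C)[C@H](O[Si](C)(C)C(C)(C)C)CC/C(C)=C\CO[Si](C)(C)C(C)(C)C | intermediate
13 | cross-conjugated dienol trimethylsilyl ether (C11=C12–OTMS, C13=C14) of 12 | CC(=O)OC[C@@H]1[C@](C)(C=CC(O[Si](C)(C)C)=C1C)[C@H](O[Si](C)(C)C(C)(C)C)CC/C(C)=C\CO[Si](C)(C)C(C)(C)C | intermediate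
14 | (11S)-11-trimethylsilyloxy enone | CC(=O)OC[C@@H]1[C@](C)(C=CC(=O)[C@@]1(C)O[Si](C)(C)C)[C@H](O[Si](C)(C)C(C)(C)C)CC/C(C)=C\CO[Si](C)(C)C(C)(C)C | intermediate
15 | (11S)-11-hydroxy enone, 9-acetate, 2,7-bis-TBS ether | CC(=O)OC[C@@H]1[C@](C)(C=CC(=O)[C@@]1(C)O)[C@H](O[Si](C)(C)C(C)(C)C)CC/C(C)=C\CO[Si](C)(C)C(C)(C)C | intermediate
16 | 12,12-ethylenedioxy ketal of 15 | CC(=O)OC[C@@H]1[C@](C)(C=CC2(OCCO2)[C@@]1(C)O)[C@H](O[Si](C)(C)C(C)(C)C)CC/C(C)=C\CO[Si](C)(C)C(C)(C)C | intermediate
17 | 12,12-ethylenedioxy ketal with free 9-OH and 11-OH, 2,7-bis-TBS ether | OC[C@@H]1[C@](C)(C=CC2(OCCO2)[C@@]1(C)O)[C@H](O[Si](C)(C)C(C)(C)C)CC/C(C)=C\CO[Si](C)(C)C(C)(C)C | intermediate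
18 | C9 aldehyde of 17 | O=C[C@@H]1[C@](C)(C=CC2(OCCO2)[C@@]1(C)O)[C@H](O[Si](C)(C)C(C)(C)C)CC/C(C)=C\CO[Si](C)(C)C(C)(C)C | intermediate
19 | propargyl alcohol | C#CCO | starting material
20 | 3-(methoxymethoxy)prop-1-yne | C#CCOCOC | intermediate
21 | 1-(methoxymethoxy)propa-1,2-diene | C=C=COCOC | intermediate
22 | 1-lithio-1-(methoxymethoxy)propa-1,2-diene | [Li]C(OCOC)=C=C | intermediate
23 | (9R)-carbinol carrying the 8-(methoxymethoxy)allene (C8=C17=C18), 12-ketal, 2,7-bis-TBS ether | O[C@@H](C(OCOC)=C=C)[C@@H]1[C@](C)(C=CC2(OCCO2)[C@@]1(C)O)[C@H](O[Si](C)(C)C(C)(C)C)CC/C(C)=C\CO[Si](C)(C)C(C)(C)C | intermediate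
24 | 2,7,9,11-tetraol of 23 | O[C@@H](C(OCOC)=C=C)[C@@H]1[C@](C)(C=CC2(OCCO2)[C@@]1(C)O)[C@H](O)CC/C(C)=C\CO | intermediate
25 | (5Z)-C7 enal carrying the 8-(methoxymethoxy)allene, 2,9,11-triol, 12-ketal | O[C@@H](C(OCOC)=C=C)[C@@H]1[C@](C)(C=CC2(OCCO2)[C@@]1(C)O)[C@H](O)CC/C(C)=C\C=O | intermediate
26 | allylnickel carboxylate from 25 and CO2 (oxanickelacyclopentanone, σ-allyl form drawn, C8=C17 geometry fluxional) | O[C@@H](C(OCOC)=C3C[Ni]OC3=O)[C@@H]1[C@](C)(C=CC2(OCCO2)[C@@]1(C)O)[C@H](O)CC/C(C)=C\C=O | intermediate
27 | (7S,8S)-seco hydroxy acid with the ten-membered ring closed (7-OH, 8-OMOM, C17(=CH2)CO2H) | O[C@@H]1[C@@H]2[C@](C)(C=CC3(OCCO3)[C@@]2(C)O)[C@H](O)CC/C(C)=C\[C@H](O)[C@@]1(OCOC)C(=C)C(=O)O | intermediate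
28 | (7S,8R)-α-methylene-γ-lactone, 8-O-MOM, 2,9,11-triol, 12-ketal | O[C@@H]1[C@@H]2[C@](C)(C=CC3(OCCO3)[C@@]2(C)O)[C@H](O)CC/C(C)=C\[C@@H]2OC(=O)C(=C)[C@]21OCOC | intermediate
29 | (17R)-α-methyl lactone, 8-O-MOM, 2,9,11-triol, 12-ketal | O[C@@H]1[C@@H]2[C@](C)(C=CC3(OCCO3)[C@@]2(C)O)[C@H](O)CC/C(C)=C\[C@@H]2OC(=O)[C@H](C)[C@]21OCOC | intermediate
30 | 2,9-diacetate of 29 | CC(=O)O[C@@H]1[C@@H]2[C@](C)(C=CC3(OCCO3)[C@@]2(C)O)[C@H](OC(C)=O)CC/C(C)=C\[C@@H]2OC(=O)[C@H](C)[C@]21OCOC | intermediate
31 | CNP0255369.2, (1S,2R,5Z,7S,8S,9R,10S,11S,17R)-2,9-diacetoxy-8,11-dihydroxy-12-oxobriara-5,13-diene 7,19-lactone | CC(=O)O[C@@H]1[C@@H]2[C@](C)(C=CC(=O)[C@@]2(C)O)[C@H](OC(C)=O)CC/C(C)=C\[C@@H]2OC(=O)[C@H](C)[C@]21O | target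

**Totals**

Total step count: 19. Longest linear sequence: 15 steps (steps 1, 2, 5–10, 13–19).

**Three steps most likely to fail**

Step 16 (key step). Nickel may bind or couple the enal before CO2 is captured, DBU may isomerise the Z-enal, the allyl unit may react through C18 or between molecules instead of closing the ten-membered ring, or the wrong facial combination at C7/C8 may result. The fallback sets out from 25 and comes back at 28, forming the two bonds in separate operations by known reaction types. A copper-catalysed borylative allene–aldehyde coupling (CuCl, PCy3, NaOtBu, B2pin2, THF, high dilution) would place boron on C17 and close C7–C8 through the allylcopper, giving the macrocyclic alkenylboronate F1. Oxidative carbonylation of the alkenylboronate (Pd(OAc)2, p-benzoquinone, CO, THF) would then install C19 on C17 and lactonise with 7-OH to give 28.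

Step 17. Hydrogen may be delivered from the face opposite C9 if coordination by the MOM ether competes with 9-OH, and the other alkenes may be reduced. The fallback sets out from 28 and comes back at 29, replacing kinetic delivery by thermodynamic control. Conjugate reduction of the α-methylene lactone with [CuH(PPh3)]6 in toluene, with protonation of the enolate from the less hindered face, is expected to give mainly the 17-epimeric lactone F2. Equilibration with DBU in toluene should then convert it into the more stable 17R epimer 29 (Me-18 trans to the bulky C9 arm).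

Step 13. Facial selectivity in the addition to the aldehyde may be poor if chelated and non-chelated transition states compete, and the basic reagent may enolise the aldehyde.

**Further compounds**

F1 | step 16 | macrocyclic (7S,8S)-7-hydroxy-8-(methoxymethoxy) alkenylboronate (C17–Bpin, C17=C18H2) | O[C@@H]1[C@@H]2[C@](C)(C=CC3(OCCO3)[C@@]2(C)O)[C@H](O)CC/C(C)=C\[C@H](O)[C@@]1(OCOC)C(=C)B4OC(C)(C)C(C)(C)O4
F2 | step 17 | (17S)-epimer of lactone 29 | O[C@@H]1[C@@H]2[C@](C)(C=CC3(OCCO3)[C@@]2(C)O)[C@H](O)CC/C(C)=C\[C@@H]2OC(=O)[C@@H](C)[C@]21OCOC
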